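**Strategy.** Ring C (O1–C2–C3–C4–C4a–C8a, isoflavan numbering) is disconnected at two bonds at once, O1–C8a and C4–C4a. The four-atom piece O1–C2–C3–C4, with ring B on C3, is symmetric about C3. It therefore comes from a prochiral 3-aryloxetane, whose catalytic enantioselective opening with TMSBr sets C3 and gives an (S)-bromohydrin. The key step, a palladium/norbornene (Catellani-type) annulation, joins this bromohydrin to a ring A iodide. It exploits that C8a sits between C8 (OMe, the required ortho blocker) and C4a (H). C4a–H is alkylated, C8a is etherified and ring C closes, all in one operation. Debenzylation and aerobic oxidation of ring B to the quinone finish the synthesis.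

Key step: step 7

Assumption: the sense of induction of the squaramide in step 6 is matched to (S)-11 by the choice of catalyst enantiomer, both enantiomers being accessible from the corresponding amino acid.

Step 1
Reactants: 1 2,6-dimethoxyphenol
Product: 2 2-(benzyloxy)-1,3-dimethoxybenzene
Conditions: BnBr, K2CO3, DMF, 60 °C
Reagents that add atoms: benzyl bromide, BrCc1ccccc1
Why: Williamson ether synthesis on the only nucleophilic site; capping the phenol also removes its para-directing power, so that step 2 is steered by the two OMe groups.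

Step 2
Reactants: 2 2-(benzyloxy)-1,3-dimethoxybenzene
Product: 3 2-(benzyloxy)-4-iodo-1,3-dimethoxybenzene
Conditions: NIS, TFA (cat.), MeCN, rt, dark
Reagents that add atoms: N-iodosuccinimide, O=C1CCC(=O)N1I
Why: Electrophilic aromatic iodination at C4 (equivalent to C6), which is ortho to one in-plane OMe and para to the other, whereas the twisted central benzyloxy group activates C5 only weakly, as in 1,2,3-trialkoxybenzenes generally.

Step 3
Reactants: 4 2,3-dimethoxy-1,4-benzoquinone
Product: 6 1,4-bis(benzyloxy)-2,3-dimethoxybenzene, via 2,3-dimethoxyhydroquinone 5 (not isolated)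
Conditions: Na2S2O4, Et2O–H2O, rt; then BnBr, K2CO3, DMF, 60 °C, N2
Reagents that add atoms: benzyl bromide, BrCc1ccccc1
Why: Dithionite reduction of the quinone and double Williamson benzylation store ring B at the hydroquinone level under groups that fall together with the ring A benzyl ether in step 8.

Step 4
Reactants: 6 1,4-bis(benzyloxy)-2,3-dimethoxybenzene
Product: 7 1,4-bis(benzyloxy)-5-bromo-2,3-dimethoxybenzene
Conditions: NBS (1.0 equiv), MeCN, 0 °C to rt, dark
Reagents that add atoms: N-bromosuccinimide, O=C1CCC(=O)N1Br
Why: Ionic electrophilic aromatic bromination; the two free ring positions are equivalent, the first bromine slows a second substitution, and the benzyl phenyl rings are far less activated.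

Step 5
Reactants: 7 1,4-bis(benzyloxy)-5-bromo-2,3-dimethoxybenzene; 8 3-bromooxetane
Product: 9 3-[2,5-bis(benzyloxy)-3,4-dimethoxyphenyl]oxetane
Conditions: NiCl2·glyme (10 mol %), 1,10-phenanthroline (20 mol %), NaBF4, 4-ethylpyridine, Mn powder, MeOH, 60 °C
Reagents that add atoms: none
Why: Nickel-catalysed reductive cross-electrophile coupling, in which the aryl bromide adds to low-valent nickel, the oxetan-3-yl radical from 8 is captured at nickel and reductive elimination forms the C(sp2)–C(sp3) bond, a reaction type established for saturated heterocyclic bromides.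

Step 6
Reactants: 9 3-[2,5-bis(benzyloxy)-3,4-dimethoxyphenyl]oxetane
Product: 11 (S)-3-bromo-2-[2,5-bis(benzyloxy)-3,4-dimethoxyphenyl]propan-1-ol, via trimethylsilyl ether 10 (not isolated)
Conditions: TMSBr (1.2 equiv), chiral squaramide hydrogen-bond donor of the tert-leucine 2-arylpyrrolidine amide type (5 mol %), t-BuOMe, −78 °C; then MeOH, −78 °C to rt
Reagents that add atoms: bromotrimethylsilane, C[Si](C)(C)Br
Why: Enantioselective desymmetrising oxetane opening under anion-binding catalysis: TMSBr silylates the oxetane oxygen, and the squaramide holds the bromide of the ion pair and delivers it by SN2 to one of the two enantiotopic CH2–O carbons, which makes C3 stereogenic (S) without any bond to C3 being formed or broken.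

Step 7
Reactants: 3 2-(benzyloxy)-4-iodo-1,3-dimethoxybenzene; 11 (S)-3-bromo-2-[2,5-bis(benzyloxy)-3,4-dimethoxyphenyl]propan-1-ol
Product: 12 (S)-7-(benzyloxy)-3-[2,5-bis(benzyloxy)-3,4-dimethoxyphenyl]-6,8-dimethoxychroman
Conditions: Pd(OAc)2 (10 mol %), RuPhos (20 mol %), norbornene (1 equiv), Cs2CO3 (3 equiv), 1,4-dioxane, 100 °C
Reagents that add atoms: none
Why: Proposed new method: zerovalent palladium inserts into the C8a–I bond of 3, norbornene carbopalladation and palladation of C4a–H give the aryl–norbornyl palladacycle, this takes up the primary C–Br of 11 (or the iodide formed from it by exchange with released iodide) to reach tetravalent palladium and reductively eliminates to forge C4–C4a, after which the doubly ortho-flanked arylpalladium expels norbornene by β-carbon elimination, binds the pendant alkoxide and forms O1–C8a. The closest known reaction types are the Catellani annulations of aryl iodides with epoxides (to 2,3-dihydrobenzofurans) and with bromoalkylamines (to indolines and tetrahydroquinolines) and the palladium-catalysed intramolecular etherification of aryl halides with primary alcohols to chromans; new are a 3-bromopropanol as the two-ended partner and a six-membered C–O closure at the ipso carbon. Ring C closes by C(aryl)–O reductive elimination from a seven-membered oxapalladacycle of divalent palladium. No stereocentre is formed and no bond to C3 is touched, so the S configuration of 11 is carried into 12, provided that reductive elimination from the tetravalent alkylpalladium outruns β-hydride loss at C3, as is usual in Catellani alkylations. Site selectivity is secured by the substrate, because C8 bears the OMe group that the sequence needs as ortho blocker and C4a is the only ortho C–H. The step also needs C–O bond formation to win over β-hydride elimination of the palladium alkoxide and over arylation of C6′–H of ring B, which rests on the bulky dialkylbiarylphosphine and on carbonate as the only stoichiometric base.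

Step 8
Reactants: 12 (S)-7-(benzyloxy)-3-[2,5-bis(benzyloxy)-3,4-dimethoxyphenyl]-6,8-dimethoxychroman
Product: 14 2,3-dimethoxy-5-[(3S)-7-hydroxy-6,8-dimethoxychroman-3-yl]cyclohexa-2,5-diene-1,4-dione (CNP0121136.1), via hydroquinone 13 (not isolated)
Conditions: H2 (1 atm), Pd/C, EtOAc–MeOH, rt; filter; then O2 (1 atm), silica gel, EtOAc, rt
Reagents that add atoms: none
Why: Hydrogenolysis of the three aryl benzyl ethers followed by autoxidation; the electron-rich 2,3-dimethoxyhydroquinone of ring B is oxidised by O2 far more readily than the lone 7-OH phenol of ring A, and the neutral medium leaves C3 untouched.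

**Compound list**
1 | 2,6-dimethoxyphenol | COc1cccc(OC)c1O | starting material
2 | 2-(benzyloxy)-1,3-dimethoxybenzene | COc1cccc(OC)c1OCc1ccccc1 | intermediate
3 | 2-(benzyloxy)-4-iodo-1,3-dimethoxybenzene | COc1ccc(I)c(OC)c1OCc1ccccc1 | intermediate
4 | 2,3-dimethoxy-1,4-benzoquinone | COC1=C(OC)C(=O)C=CC1=O | starting material
5 | 2,3-dimethoxyhydroquinone (not isolated) | COc1c(O)ccc(O)c1OC | intermediate
6 | 1,4-bis(benzyloxy)-2,3-dimethoxybenzene | COc1c(OCc2ccccc2)ccc(OCc2ccccc2)c1OC | intermediate
7 | 1,4-bis(benzyloxy)-5-bromo-2,3-dimethoxybenzene | COc1c(OCc2ccccc2)cc(Br)c(OCc2ccccc2)c1OC | intermediate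
8 | 3-bromooxetane | BrC1COC1 | starting material
9 | 3-[2,5-bis(benzyloxy)-3,4-dimethoxyphenyl]oxetane | COc1c(OCc2ccccc2)cc(C2COC2)c(OCc2ccccc2)c1OC | intermediate
10 | (S)-[3-bromo-2-[2,5-bis(benzyloxy)-3,4-dimethoxyphenyl]propoxy]trimethylsilane (not isolated) | COc1c(OCc2ccccc2)cc([C@H](CBr)CO[Si](C)(C)C)c(OCc2ccccc2)c1OC | intermediate
11 | (S)-3-bromo-2-[2,5-bis(benzyloxy)-3,4-dimethoxyphenyl]propan-1-ol | COc1c(OCc2ccccc2)cc([C@H](CBr)CO)c(OCc2ccccc2)c1OC | intermediate
12 | (S)-7-(benzyloxy)-3-[2,5-bis(benzyloxy)-3,4-dimethoxyphenyl]-6,8-dimethoxychroman | COc1c(OCc2ccccc2)cc([C@H]2COc3c(cc(OC)c(OCc4ccccc4)c3OC)C2)c(OCc2ccccc2)c1OC | intermediate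
13 | 2,3-dimethoxy-5-[(3S)-7-hydroxy-6,8-dimethoxychroman-3-yl]benzene-1,4-diol (not isolated) | COc1c(O)cc([C@H]2COc3c(cc(OC)c(O)c3OC)C2)c(O)c1OC | intermediate
14 | 2,3-dimethoxy-5-[(3S)-7-hydroxy-6,8-dimethoxychroman-3-yl]cyclohexa-2,5-diene-1,4-dione | COC1=C(OC)C(=O)C([C@H]2COc3c(cc(OC)c(O)c3OC)C2)=CC1=O | target

Total step count: 8. Longest linear sequence: 6 steps (4 to 14, steps 3 to 8).

**Steps most likely to fail**

(a) Step 7.
- Uptake of the β-branched bromide by the palladacycle may be slow, so that norbornene-retaining reductive elimination takes over.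
- The base may re-close the bromohydrin to the achiral oxetane, which would cost material but not enantiopurity.
- At the last stage, β-hydride elimination of the palladium alkoxide or C–H arylation of ring B may compete with C–O bond formation.

The fallback uses known chemistry, sets out from 3 and 11 and comes back at 12. Copper-catalysed hydroxylation of 3 (CuI, 1,10-phenanthroline, KOH, DMSO–H2O, 100 °C) gives 3-(benzyloxy)-2,4-dimethoxyphenol F1. Amine-catalysed ortho-bromination (NBS, cat. i-Pr2NH, CH2Cl2, 0 °C) gives 3-(benzyloxy)-6-bromo-2,4-dimethoxyphenol F2. Mitsunobu etherification of F2 with the primary alcohol of 11 (PPh3, DIAD, THF) gives (S)-1,4-bis(benzyloxy)-5-{1-bromo-3-[3-(benzyloxy)-6-bromo-2,4-dimethoxyphenoxy]propan-2-yl}-2,3-dimethoxybenzene F3. A Parham cyclisation (n-BuLi, THF, −100 °C) then runs by selective aryl bromine–lithium exchange and intramolecular SN2 at CH2Br. This closes C4–C4a, and with it ring C, to give 12.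

(b) Step 6.
- The ortho-benzyloxy group of ring B may disturb the fit in the catalyst pocket, so that the two enantiotopic CH2 groups are poorly discriminated.
- The very electron-rich aryl group may participate as a neighbouring group, which would lead to aryl migration.

The fallback sets out from 7 and comes back at 11. Palladium-catalysed arylation of diethyl malonate with 7 (Pd(dba)2, P(t-Bu)3, K3PO4, toluene, 70 °C) gives diethyl 2-[2,5-bis(benzyloxy)-3,4-dimethoxyphenyl]malonate F4. Reduction with LiAlH4 (THF, 0 °C) gives 2-[2,5-bis(benzyloxy)-3,4-dimethoxyphenyl]propane-1,3-diol F5. Lipase-catalysed desymmetrising monoacetylation (lipase chosen by screening, vinyl acetate, t-BuOMe) gives (R)-2-[2,5-bis(benzyloxy)-3,4-dimethoxyphenyl]-3-hydroxypropyl acetate F6. An Appel reaction (CBr4, PPh3, CH2Cl2, 0 °C) gives (S)-3-bromo-2-[2,5-bis(benzyloxy)-3,4-dimethoxyphenyl]propyl acetate F7. Acid-catalysed methanolysis (cat. AcCl, MeOH, rt) then gives 11.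

(c) Step 5. Hydrodehalogenation and homocoupling of the hindered, electron-rich aryl bromide may outrun the capture of the oxetanyl radical.

The fallback sets out from 7 and comes back at 9. It replaces the reductive coupling of two electrophiles by a coupling with a preformed aryl nucleophile. Bromine–lithium exchange and borylation (n-BuLi, THF, −78 °C; B(Oi-Pr)3; aqueous NH4Cl) give [2,5-bis(benzyloxy)-3,4-dimethoxyphenyl]boronic acid F8. This is joined to commercial 3-iodooxetane by a nickel-catalysed alkyl Suzuki–Miyaura coupling (NiI2, trans-2-aminocyclohexanol hydrochloride, NaHMDS, i-PrOH, 80 °C) to give 9.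

**Further compounds**
F1 | step 7 | 3-(benzyloxy)-2,4-dimethoxyphenol | COc1ccc(O)c(OC)c1OCc1ccccc1
F2 | step 7 | 3-(benzyloxy)-6-bromo-2,4-dimethoxyphenol | COc1cc(Br)c(O)c(OC)c1OCc1ccccc1
F3 | step 7 | (S)-1,4-bis(benzyloxy)-5-{1-bromo-3-[3-(benzyloxy)-6-bromo-2,4-dimethoxyphenoxy]propan-2-yl}-2,3-dimethoxybenzene | COc1c(OCc2ccccc2)cc([C@H](CBr)COc2c(Br)cc(OC)c(OCc3ccccc3)c2OC)c(OCc2ccccc2)c1OC
F4 | step 6 | diethyl 2-[2,5-bis(benzyloxy)-3,4-dimethoxyphenyl]malonate | CCOC(=O)C(C(=O)OCC)c1cc(OCc2ccccc2)c(OC)c(OC)c1OCc1ccccc1
F5 | step 6 | 2-[2,5-bis(benzyloxy)-3,4-dimethoxyphenyl]propane-1,3-diol | OCC(CO)c1cc(OCc2ccccc2)c(OC)c(OC)c1OCc1ccccc1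
F6 | step 6 | (R)-2-[2,5-bis(benzyloxy)-3,4-dimethoxyphenyl]-3-hydroxypropyl acetate | COc1c(OCc2ccccc2)cc([C@H](CO)COC(C)=O)c(OCc2ccccc2)c1OC
F7 | step 6 | (S)-3-bromo-2-[2,5-bis(benzyloxy)-3,4-dimethoxyphenyl]propyl acetate | COc1c(OCc2ccccc2)cc([C@H](CBr)COC(C)=O)c(OCc2ccccc2)c1OC
F8 | step 5 | [2,5-bis(benzyloxy)-3,4-dimethoxyphenyl]boronic acid | OB(O)c1cc(OCc2ccccc2)c(OC)c(OC)c1OCc1ccccc1
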